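The numbers in the tables are simulated with constants of no real substance, noise included.

Two chemists disagree. Their flask holds a racemate of substrate with partner and a single-handed free catalyst, and two earlier runs stand beside it.

| setting | Wednesday's | Saturday's | flask |
|---|---|---|---|
| left-handed substrate | 49 mM | 49 mM | 49 mM |
| right-handed substrate | 49 mM | 49 mM | 49 mM |
| partner | 2.2 equiv | 2.2 equiv | 2.20 equiv |
| free catalyst | 0.045 mol% | 0.1 mol% | 0.067 mol% |
| remark | run made earlier | run made earlier |  |
| time |  |  | 10 min |

- Wednesday's (time / min: left-handed substrate / %, right-handed substrate / %): 0.833: 47.4, 50.2; 1.33: 47.9, 49.5; 2.00: 46.3, 49.2; 3.00: 44.1, 49.9; 4.00: 43.5, 50.8; 6.00: 38.2, 48.8; 10.0: 37.1, 45.2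
- Saturday's (time / min: left-handed substrate / %, right-handed substrate / %): 0.500: 48.0, 49.8; 1.50: 44.4, 50.6; 3.00: 40.8, 46.2; 4.00: 38.4, 48.5; 6.00: 36.2, 48.0; 8.00: 33.6, 47.6; 10.0: 31.3, 45.9

(each reading ± 1 percentage point)

- free catalyst is single-handed; left-handed substrate and right-handed substrate are mirror images of each other, charged as a racemate, each of them at the stated concentration
- an excess is below zero if the other one leads

1. part of the left-handed substrate and right-handed substrate charged together that has reacted at 10 min
2. excess of left-handed product over right-handed product in the product at 10 min
3. excess of right-handed substrate over left-handed substrate among what is left of the two at 10 min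

The first chemist books each substrate's loss as its own product: “Products are about 16 left and 4 right”. That view gives the forecast: c 20%, eP 60%, eS 15%.

The second chemist compares the runs at 10.0 min. Going from Wednesday's 0.045 mol% of catalyst to Saturday's 0.1 mol%, the left-handed reading drops 5.8 percentage points further, but the right-handed reading ends 0.7 points higher, a smaller shift and within a scatter of 1 point. So she doubts that the right-handed loss is catalysed product. She reads it as a leak into the mirror image (racemisation), like two tanks joined by a pipe, with flow set by the gap [right-handed substrate] − [left-handed substrate].

Even if that shift is counted as a rise in right-handed loss, right-handed product per left-handed product is 0.121. That worst case gives eP 78.4%, which she takes as a floor and not as her value, and it already stands above the forecast's 60%.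

She also defines the leak time, the mean gap times the elapsed time divided by the right-handed loss. She replaces the gap curve by its mean, taken as 0.5 of the end gap. Averaged over both runs, the end gap is 11 points and the loss 4.4 points, so the reading is 12.8 min. The error is visible: the gaps read at mid-run average 9.9 points, more than that mean. So she uses this leak time only with the same shortcut.

The flask gives c 19.1%, eP 96.1%, eS 14.6%.

    partner + free catalyst + left-handed substrate → free catalyst + left-handed product (k = 726 M⁻² s⁻¹)
    left-handed substrate ⇌ right-handed substrate (k = 6.52 × 10⁻⁴ s⁻¹)
    partner → decomposed reagent (k = 8.22 × 10⁻⁴ s⁻¹)
    2 free catalyst ⇌ resting dimer, settled at all times (K = 48400 M⁻¹)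
    partner + free catalyst + right-handed substrate → free catalyst + right-handed product (k = 12.3 M⁻² s⁻¹)
    free catalyst → spent catalyst (k = 1.33 × 10⁻⁴ s⁻¹)

The first chemist's view stands for c and eS, which rest on how much substrate has gone, and it falls 36 points short on eP. At 10.0 min this flask holds 0.377% of right-handed product, far less than the 3.6 points fall in right-handed substrate. The leak time, with this flask's end gap, predicts a fall of 4.6 points. In the neighbour with 0.27 mol% of catalyst it predicts 7.6 points, and that flask's right-handed substrate fell 6.7 points.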